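The indane is disconnected across C3–C3a and C1–C7a (C1 bears the 4-hydroxyphenyl group, C3 the alkylidene) into 3,5-dimethoxybenzyne and a three-carbon unit that already carries both aryl groups. One aryne (3+2) annulation of an enantiopure trans-2,3-diarylcyclopropane-1,1-diester forms both bonds and the five-membered ring; it exploits the benzo ring, in which C7a lies next to the C7 oxygen while C3a is unactivated, the polarity of a methoxy-distorted aryne. The precursor carries a 4-methoxyphenyl donor and tert-butyl esters, which shield the carbonyl groups from the aryl anion. The gem-diester then becomes the ketone, a dibromoalkene and, by ordered hydrogenolysis and Suzuki coupling with a dihydrobenzofuran boronate, the Z-arylidene; BBr3 ends the route.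

Key step: step 7

Numbering: in the running text the core keeps the target numbering used above (C1 carries the 4-oxyphenyl group, C2 the 3,5-dioxyphenyl group, C3 is the former malonate carbon); the systematic names count the five-membered ring from the other end.

Assumption: the antipodes written for the two chiral controllers, (1S,4S,5S)-isothiocineole and Rh2(S-PTAD)4, are taken to give the drawn configurations by analogy with their aldehyde epoxidations and ether C–H insertions; if either sense of induction proves opposite on these substrates, its mirror-image form is used and nothing else changes.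

Step 1
Reactants: 1 3,5-dimethoxybenzaldehyde; 2 di-tert-butyl malonate
Product: 3 di-tert-butyl 2-(3,5-dimethoxybenzylidene)malonate
Conditions: piperidine (cat.), AcOH (cat.), toluene, reflux (Dean–Stark)
Reagents that add atoms: none
Why: Knoevenagel condensation of an aromatic aldehyde with a malonate, driven by azeotropic removal of water; no stereocentre is formed.

Step 2
Reactants: 4 4-methoxybenzyl bromide; 5 (1S,4S,5S)-isothiocineole
Product: 6 (1S,4S,5S,6S)-6-(4-methoxybenzyl)-4,7,7-trimethyl-6-thiabicyclo[3.2.1]octan-6-ium triflate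
Conditions: LiOTf, CH2Cl2/H2O, rt
Reagents that add atoms: lithium triflate, [Li+].[O-]S(=O)(=O)C(F)(F)F
Why: SN2 S-alkylation of the sulfide by the reactive benzylic bromide with anion metathesis to the non-nucleophilic triflate; the exo lone pair of the bicyclic sulfide should be alkylated, so one sulfonium diastereomer is expected.

Step 3
Reactants: 3 di-tert-butyl 2-(3,5-dimethoxybenzylidene)malonate; 6 the sulfonium triflate
Product: 7 di-tert-butyl (2R,3R)-2-(3,5-dimethoxyphenyl)-3-(4-methoxyphenyl)cyclopropane-1,1-dicarboxylate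
Conditions: Cs2CO3, MeCN, 0 °C to rt; recrystallisation
Reagents that add atoms: none
Why: Sulfur-ylide cyclopropanation (Michael-initiated ring closure): the chiral benzylide should add by its open face to the β-carbon of 3 and the malonate then displaces the sulfide with inversion, so the reagent fixes the 4-methoxyphenyl carbon (3R) and the anti betaine fixes C2 (2R) trans to it, while the sulfide is recovered.

Step 4
Reactants: 8 3,5-dimethoxyphenol
Product: 9 3,5-dimethoxyphenyl N-isopropylcarbamate
Conditions: iPrNCO, Et3N (cat.), CH2Cl2, rt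
Reagents that add atoms: isopropyl isocyanate, CC(C)N=C=O
Why: Addition of the phenol to an isocyanate installs a carbamate that directs metalation and can later be removed under mild base.

Step 5
Reactants: 9 3,5-dimethoxyphenyl N-isopropylcarbamate
Product: 11 3,5-dimethoxy-2-(trimethylsilyl)phenyl N-isopropylcarbamate, via N-silyl carbamate 10 (not isolated)
Conditions: TBSOTf, TMEDA, Et2O, 0 °C to rt; n-BuLi, TMEDA, −78 °C; TMSCl; aq NaHSO4
Reagents that add atoms: chlorotrimethylsilane, C[Si](C)(C)Cl
Why: Directed ortho-metalation: after transient N-silylation the carbamate and the 3-methoxy group together direct lithiation to C2, and TMSCl traps the aryllithium.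

Step 6
Reactants: 11 3,5-dimethoxy-2-(trimethylsilyl)phenyl N-isopropylcarbamate
Product: 13 3,5-dimethoxy-2-(trimethylsilyl)phenyl trifluoromethanesulfonate, via silylphenol 12 (not isolated)
Conditions: DBU, Et2NH, MeCN, 40 °C; then PhNTf2, rt
Reagents that add atoms: N-phenylbis(trifluoromethanesulfonimide), O=S(=O)(N(c1ccccc1)S(=O)(=O)C(F)(F)F)C(F)(F)F
Why: Base-induced carbamate cleavage (E1cB to the isocyanate, scavenged by the amine) followed by O-triflation of the phenoxide in the same flask gives the ortho-silylaryl triflate aryne precursor.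

Step 7
Reactants: 7 di-tert-butyl (2R,3R)-2-(3,5-dimethoxyphenyl)-3-(4-methoxyphenyl)cyclopropane-1,1-dicarboxylate; 13 3,5-dimethoxy-2-(trimethylsilyl)phenyl trifluoromethanesulfonate
Product: 16 di-tert-butyl (2R,3R)-2-(3,5-dimethoxyphenyl)-4,6-dimethoxy-3-(4-methoxyphenyl)-2,3-dihydro-1H-indene-1,1-dicarboxylate, via 3,5-dimethoxybenzyne 14 (not isolated), via ring-opened iodomalonate anion 15 (not isolated)
Conditions: Bu4N[Ph3SiF2] (TBAT), Bu4NI, THF, 60 °C, slow addition of 13
Reagents that add atoms: none
Why: Proposed new method: iodide opens 7 by SN2 at the 4-methoxybenzylic carbon (inversion) to the γ-iodomalonate 15, its carbanion adds to the aryne carbon remote from the flanking methoxy group (C3–C3a), and the aryl anion left at C7a displaces iodide (C1–C7a); the closest known reactions are the arylation and σ-insertion of malonates with arynes and the halide-triggered (3+2) annulations of donor–acceptor cyclopropanes with imines or aldehydes. The ring closes in the 5-exo-tet mode after the first bond has formed intermolecularly. The C1 stereocentre is controlled by double inversion (net retention of the cyclopropane configuration) and, should the benzylic iodide epimerise or ionise, by the untouched C2 stereocentre, which places the 4-methoxyphenyl group trans to its aryl neighbour. The step needs the aryne regiochemistry and closure at carbon instead of at an ester: the first is secured by the inductive effect and distortion of the methoxy group next to C7a, the second by the tert-butyl esters, which block 4-exo attack on a carbonyl group, and by the high reactivity of the 4-methoxybenzylic iodide. A medium without acidic C–H bonds keeps halide addition to the aryne reversible, so that the small equilibrium share of 15 can still capture it.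

Step 8
Reactants: 16 the indane di-tert-butyl diester
Product: 18 (2S,3R)-2-(3,5-dimethoxyphenyl)-4,6-dimethoxy-3-(4-methoxyphenyl)-2,3-dihydro-1H-indene-1-carboxylic acid (C1 epimers), via malonic diacid 17 (not isolated)
Conditions: TsOH·H2O (cat.), toluene, 100 °C
Reagents that add atoms: none
Why: Acid-catalysed tert-butyl ester cleavage (loss of isobutene) and thermal decarboxylation of the aryl-substituted malonic acid; the two aryl-bearing stereocentres are not touched (the C2 descriptor changes only through the priority rules).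

Step 9
Reactants: 18 the indane-1-carboxylic acid
Product: 20 (2R,3R)-2-(3,5-dimethoxyphenyl)-4,6-dimethoxy-3-(4-methoxyphenyl)-2,3-dihydro-1H-inden-1-one, via α-hydroperoxy acid 19 (not isolated)
Conditions: LiN(iPr)2 (LDA, 2.5 equiv), THF, −78 to 0 °C; O2, −78 °C; aq HCl, rt
Reagents that add atoms: dioxygen, O=O
Why: Oxidative decarboxylation through α-oxygenation of the carboxylic acid dianion: the enediolate is trapped by O2 and the α-hydroperoxy acid loses CO2 and water on acidification, an anionic path that avoids a cation at the ring carbon and its elimination towards C2; the α-aryl centre C2 can only relax to the more stable trans ketone.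

Step 10
Reactants: 20 the indanone
Product: 22 (2R,3R)-1-(dibromomethylidene)-2-(3,5-dimethoxyphenyl)-4,6-dimethoxy-3-(4-methoxyphenyl)-2,3-dihydro-1H-indene, via hydrazone 21 (not isolated)
Conditions: N2H4·H2O, EtOH, 80 °C; then CBr4, CuCl (cat.), aq NH3, DMSO, rt
Reagents that add atoms: carbon tetrabromide, BrC(Br)(Br)Br
Why: Hydrazone formation followed by the copper-catalysed olefination of N-unsubstituted hydrazones with CBr4 turns the hindered, enolisable ketone into the gem-dibromoalkene under mild basic conditions that keep C2 in its trans arrangement.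

Step 11
Reactants: 22 the dibromoalkene
Product: 23 (1Z,2R,3R)-1-(bromomethylidene)-2-(3,5-dimethoxyphenyl)-4,6-dimethoxy-3-(4-methoxyphenyl)-2,3-dihydro-1H-indene
Conditions: Bu3SnH, Pd(PPh3)4 (cat.), toluene, rt
Reagents that add atoms: none
Why: Palladium-catalysed stannane hydrogenolysis of a gem-dibromoalkene: zerovalent palladium should insert into the bromide anti to the fused benzene ring, because the syn bromide is pressed against the peri hydrogen, so hydride replaces the anti bromide with retention and the Z bromide remains.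

Step 12
Reactants: 24 5-bromo-2-hydroxybenzonitrile; 4 4-methoxybenzyl bromide
Product: 25 5-bromo-2-[(4-methoxybenzyl)oxy]benzonitrile
Conditions: K2CO3, DMF, rt
Reagents that add atoms: none
Why: Williamson etherification of the phenoxide with the benzylic bromide installs the CH2 group that later becomes C2 of the dihydrobenzofuran.

Step 13
Reactants: 25 5-bromo-2-[(4-methoxybenzyl)oxy]benzonitrile; 26 1-bromo-3,5-dimethoxybenzene
Product: 29 [5-bromo-2-[(4-methoxybenzyl)oxy]phenyl](3,5-dimethoxyphenyl)methanone hydrazone, via aryl Grignard reagent 27 (not isolated), via N–H ketimine 28 (not isolated)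
Conditions: Mg, THF, reflux; 25, THF, 60 °C; MeOH; then N2H4·H2O, AcOH, EtOH, 80 °C
Reagents that add atoms: hydrazine hydrate, NN.O
Why: Grignard addition to the nitrile stops at the ketimine, and transimination of the N–H ketimine with hydrazine should be easier than condensation of the corresponding hindered diaryl ketone.

Step 14
Reactants: 29 the diaryl ketone hydrazone
Product: 31 (2R,3S)-5-bromo-3-(3,5-dimethoxyphenyl)-2-(4-methoxyphenyl)-2,3-dihydro-1-benzofuran (cis), via diaryldiazomethane 30 (not isolated)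
Conditions: MnO2, CH2Cl2, 0 °C, filtration; Rh2(S-PTAD)4 (1 mol%), CH2Cl2, −20 °C to rt
Reagents that add atoms: none
Why: Oxidation of the hydrazone to the diazo compound and dirhodium-catalysed intramolecular 1,5 C–H insertion of the donor/donor carbene into the benzylic ether C–H bond; the chiral carboxylate catalyst sets C3 (3S) and the concerted insertion should give the cis ring (2R).

Step 15
Reactants: 31 the cis-dihydrobenzofuran
Product: 32 (2S,3S)-5-bromo-3-(3,5-dimethoxyphenyl)-2-(4-methoxyphenyl)-2,3-dihydro-1-benzofuran (trans)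
Conditions: CF3CO2H, CH2Cl2, 0 °C to rt
Reagents that add atoms: none
Why: Acid-mediated epimerisation: reversible ionisation of the C2–O bond to the 4-methoxybenzylic cation and reclosure lead to the thermodynamically preferred trans isomer (2S), with C3 untouched.

Step 16
Reactants: 32 the trans-dihydrobenzofuran bromide
Product: 33 2-[(2S,3S)-3-(3,5-dimethoxyphenyl)-2-(4-methoxyphenyl)-2,3-dihydro-1-benzofuran-5-yl]-4,4,5,5-tetramethyl-1,3,2-dioxaborolane
Conditions: B2pin2, Pd(dppf)Cl2 (cat.), KOAc, dioxane, 90 °C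
Reagents that add atoms: bis(pinacolato)diboron, CC1(C)OB(OC1(C)C)B1OC(C)(C)C(C)(C)O1
Why: Miyaura borylation of the aryl bromide under weakly basic conditions that leave both stereocentres alone.

Step 17
Reactants: 23 the Z bromoalkene; 33 the dihydrobenzofuran boronate
Product: 34 (1Z,2R,3R)-2-(3,5-dimethoxyphenyl)-1-{[(2S,3S)-3-(3,5-dimethoxyphenyl)-2-(4-methoxyphenyl)-2,3-dihydro-1-benzofuran-5-yl]methylidene}-4,6-dimethoxy-3-(4-methoxyphenyl)-2,3-dihydro-1H-indene
Conditions: Pd(OAc)2, SPhos, K3PO4, dioxane/H2O, 70 °C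
Reagents that add atoms: none
Why: Suzuki–Miyaura coupling proceeds with retention at the alkenyl bromide, so the aryl group takes the position syn to the fused ring and the Z alkene results.

Step 18
Reactants: 34 the octamethyl ether
Product: 35 (1Z,2R,3R)-2-(3,5-dihydroxyphenyl)-1-{[(2S,3S)-3-(3,5-dihydroxyphenyl)-2-(4-hydroxyphenyl)-2,3-dihydro-1-benzofuran-5-yl]methylidene}-3-(4-hydroxyphenyl)-2,3-dihydro-1H-indene-4,6-diol (CNP0184753.4)
Conditions: BBr3, CH2Cl2, −78 to 0 °C; then MeOH, aq NaHCO3
Reagents that add atoms: none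
Why: Lewis-acid cleavage of the eight aryl methyl ethers with BBr3; the aprotic conditions at low temperature should spare the alkene geometry, and any reversible opening of the dihydrobenzofuran C2–O bond returns the trans ring.

Compound list

1 | 3,5-dimethoxybenzaldehyde | COc1cc(C=O)cc(OC)c1 | starting material
2 | di-tert-butyl malonate | CC(C)(C)OC(=O)CC(=O)OC(C)(C)C | starting material
3 | di-tert-butyl 2-(3,5-dimethoxybenzylidene)malonate | COc1cc(C=C(C(=O)OC(C)(C)C)C(=O)OC(C)(C)C)cc(OC)c1 | intermediate
4 | 4-methoxybenzyl bromide | COc1ccc(CBr)cc1 | starting material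
5 | (1S,4S,5S)-4,7,7-trimethyl-6-thiabicyclo[3.2.1]octane (isothiocineole) | C[C@H]1CC[C@H]2C[C@@H]1SC2(C)C | starting material
6 | (1S,4S,5S,6S)-6-(4-methoxybenzyl)-4,7,7-trimethyl-6-thiabicyclo[3.2.1]octan-6-ium triflate (benzyl group exo on sulfur) | C[C@H]1CC[C@H]2C[C@@H]1[S@+](Cc3ccc(OC)cc3)C2(C)C.[O-]S(=O)(=O)C(F)(F)F | intermediate
7 | di-tert-butyl (2R,3R)-2-(3,5-dimethoxyphenyl)-3-(4-methoxyphenyl)cyclopropane-1,1-dicarboxylate (trans) | COc1ccc([C@H]2[C@H](c3cc(OC)cc(OC)c3)C2(C(=O)OC(C)(C)C)C(=O)OC(C)(C)C)cc1 | intermediate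
8 | 3,5-dimethoxyphenol | COc1cc(O)cc(OC)c1 | starting material
9 | 3,5-dimethoxyphenyl N-isopropylcarbamate | COc1cc(OC(=O)NC(C)C)cc(OC)c1 | intermediate
10 | 3,5-dimethoxyphenyl N-(tert-butyldimethylsilyl)-N-isopropylcarbamate (not isolated) | COc1cc(OC(=O)N(C(C)C)[Si](C)(C)C(C)(C)C)cc(OC)c1 | intermediate
11 | 3,5-dimethoxy-2-(trimethylsilyl)phenyl N-isopropylcarbamate | COc1cc(OC)c([Si](C)(C)C)c(OC(=O)NC(C)C)c1 | intermediate
12 | 3,5-dimethoxy-2-(trimethylsilyl)phenol (not isolated) | COc1cc(O)c([Si](C)(C)C)c(OC)c1 | intermediate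
13 | 3,5-dimethoxy-2-(trimethylsilyl)phenyl trifluoromethanesulfonate | COc1cc(OC)c([Si](C)(C)C)c(OS(=O)(=O)C(F)(F)F)c1 | intermediate
14 | 3,5-dimethoxybenzyne (1,2-didehydro-3,5-dimethoxybenzene; not isolated) | COC1=CC(OC)=CC#C1 | intermediate
15 | tetrabutylammonium salt of the di-tert-butyl 2-[(1S,2S)-1-(3,5-dimethoxyphenyl)-2-iodo-2-(4-methoxyphenyl)ethyl]malonate anion (benzylic carbon inverted relative to 7; not isolated) | CCCC[N+](CCCC)(CCCC)CCCC.COc1ccc([C@@H](I)[C@H](c2cc(OC)cc(OC)c2)[C-](C(=O)OC(C)(C)C)C(=O)OC(C)(C)C)cc1 | intermediate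
16 | di-tert-butyl (2R,3R)-2-(3,5-dimethoxyphenyl)-4,6-dimethoxy-3-(4-methoxyphenyl)-2,3-dihydro-1H-indene-1,1-dicarboxylate (trans) | COc1ccc([C@@H]2c3c(OC)cc(OC)cc3C(C(=O)OC(C)(C)C)(C(=O)OC(C)(C)C)[C@H]2c2cc(OC)cc(OC)c2)cc1 | intermediate
17 | (2R,3R)-2-(3,5-dimethoxyphenyl)-4,6-dimethoxy-3-(4-methoxyphenyl)-2,3-dihydro-1H-indene-1,1-dicarboxylic acid (not isolated) | COc1ccc([C@@H]2c3c(OC)cc(OC)cc3C(C(=O)O)(C(=O)O)[C@H]2c2cc(OC)cc(OC)c2)cc1 | intermediate
18 | (2S,3R)-2-(3,5-dimethoxyphenyl)-4,6-dimethoxy-3-(4-methoxyphenyl)-2,3-dihydro-1H-indene-1-carboxylic acid (mixture of C1 epimers; aryl groups trans) | COc1ccc([C@@H]2c3c(OC)cc(OC)cc3C(C(=O)O)[C@H]2c2cc(OC)cc(OC)c2)cc1 | intermediate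
19 | (2R,3R)-2-(3,5-dimethoxyphenyl)-1-hydroperoxy-4,6-dimethoxy-3-(4-methoxyphenyl)-2,3-dihydro-1H-indene-1-carboxylic acid (C1 epimers; not isolated) | COc1ccc([C@@H]2c3c(OC)cc(OC)cc3C(OO)(C(=O)O)[C@H]2c2cc(OC)cc(OC)c2)cc1 | intermediate
20 | (2R,3R)-2-(3,5-dimethoxyphenyl)-4,6-dimethoxy-3-(4-methoxyphenyl)-2,3-dihydro-1H-inden-1-one (trans) | COc1ccc([C@@H]2c3c(OC)cc(OC)cc3C(=O)[C@H]2c2cc(OC)cc(OC)c2)cc1 | intermediate
21 | hydrazone of 20, (2R,3R) (not isolated) | COc1ccc([C@@H]2c3c(OC)cc(OC)cc3C(=NN)[C@H]2c2cc(OC)cc(OC)c2)cc1 | intermediate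
22 | (2R,3R)-1-(dibromomethylidene)-2-(3,5-dimethoxyphenyl)-4,6-dimethoxy-3-(4-methoxyphenyl)-2,3-dihydro-1H-indene | COc1ccc([C@@H]2c3c(OC)cc(OC)cc3C(=C(Br)Br)[C@H]2c2cc(OC)cc(OC)c2)cc1 | intermediate
23 | (1Z,2R,3R)-1-(bromomethylidene)-2-(3,5-dimethoxyphenyl)-4,6-dimethoxy-3-(4-methoxyphenyl)-2,3-dihydro-1H-indene (bromine syn to the fused ring) | COc1ccc([C@@H]2c3c(OC)cc(OC)cc3/C(=C\Br)[C@H]2c2cc(OC)cc(OC)c2)cc1 | intermediate
24 | 5-bromo-2-hydroxybenzonitrile | N#Cc1cc(Br)ccc1O | starting material
25 | 5-bromo-2-[(4-methoxybenzyl)oxy]benzonitrile | COc1ccc(COc2ccc(Br)cc2C#N)cc1 | intermediate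
26 | 1-bromo-3,5-dimethoxybenzene | COc1cc(Br)cc(OC)c1 | starting material
27 | (3,5-dimethoxyphenyl)magnesium bromide (not isolated) | COc1cc([Mg]Br)cc(OC)c1 | intermediate
28 | [5-bromo-2-[(4-methoxybenzyl)oxy]phenyl](3,5-dimethoxyphenyl)methanimine (not isolated) | COc1ccc(COc2ccc(Br)cc2C(=N)c2cc(OC)cc(OC)c2)cc1 | intermediate
29 | [5-bromo-2-[(4-methoxybenzyl)oxy]phenyl](3,5-dimethoxyphenyl)methanone hydrazone | COc1ccc(COc2ccc(Br)cc2C(=NN)c2cc(OC)cc(OC)c2)cc1 | intermediate
30 | 4-bromo-2-[diazo(3,5-dimethoxyphenyl)methyl]-1-[(4-methoxybenzyl)oxy]benzene (not isolated) | COc1ccc(COc2ccc(Br)cc2C(=[N+]=[N-])c2cc(OC)cc(OC)c2)cc1 | intermediate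
31 | (2R,3S)-5-bromo-3-(3,5-dimethoxyphenyl)-2-(4-methoxyphenyl)-2,3-dihydro-1-benzofuran (cis) | Brc1ccc2c(c1)[C@H](c1cc(OC)cc(OC)c1)[C@H](c1ccc(OC)cc1)O2 | intermediate
32 | (2S,3S)-5-bromo-3-(3,5-dimethoxyphenyl)-2-(4-methoxyphenyl)-2,3-dihydro-1-benzofuran (trans) | Brc1ccc2c(c1)[C@H](c1cc(OC)cc(OC)c1)[C@@H](c1ccc(OC)cc1)O2 | intermediate
33 | 2-[(2S,3S)-3-(3,5-dimethoxyphenyl)-2-(4-methoxyphenyl)-2,3-dihydro-1-benzofuran-5-yl]-4,4,5,5-tetramethyl-1,3,2-dioxaborolane | CC1(C)OB(OC1(C)C)c1ccc2c(c1)[C@H](c1cc(OC)cc(OC)c1)[C@@H](c1ccc(OC)cc1)O2 | intermediate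
34 | (1Z,2R,3R)-2-(3,5-dimethoxyphenyl)-1-{[(2S,3S)-3-(3,5-dimethoxyphenyl)-2-(4-methoxyphenyl)-2,3-dihydro-1-benzofuran-5-yl]methylidene}-4,6-dimethoxy-3-(4-methoxyphenyl)-2,3-dihydro-1H-indene | COc1ccc([C@@H]2c3c(OC)cc(OC)cc3/C(=C\c3ccc4c(c3)[C@H](c3cc(OC)cc(OC)c3)[C@@H](c3ccc(OC)cc3)O4)[C@H]2c2cc(OC)cc(OC)c2)cc1 | intermediate
35 | (1Z,2R,3R)-2-(3,5-dihydroxyphenyl)-1-{[(2S,3S)-3-(3,5-dihydroxyphenyl)-2-(4-hydroxyphenyl)-2,3-dihydro-1-benzofuran-5-yl]methylidene}-3-(4-hydroxyphenyl)-2,3-dihydro-1H-indene-4,6-diol (CNP0184753.4) | Oc1ccc([C@@H]2c3c(O)cc(O)cc3/C(=C\c3ccc4c(c3)[C@H](c3cc(O)cc(O)c3)[C@@H](c3ccc(O)cc3)O4)[C@H]2c2cc(O)cc(O)c2)cc1 | target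

Total step count: 18. Longest linear sequence: 10 steps (from 3,5-dimethoxyphenol 8 through steps 4, 5, 6, 7, 8, 9, 10, 11, 17 and 18 to 35).

Steps most likely to fail

Step 7 (the labelled step). The ring-opened iodomalonate may be too scarce to intercept the aryne, the aryl anion may transfer an acyl group or be protonated before it closes the ring, and halide may consume the aryne. The fallback sets out from 7 and comes back at 16, dividing the two bond formations into known reactions. Lewis-acid-catalysed ring-opening methanolysis of 7 (Sc(OTf)3, MeOH) should give di-tert-butyl 2-[1-(3,5-dimethoxyphenyl)-2-methoxy-2-(4-methoxyphenyl)ethyl]malonate F1, with the 3,5-dimethoxyphenyl-bearing carbon unchanged and the ether carbon as a mixture. Its cesium enolate, now present in full concentration, is arylated by the aryne from 13 (CsF, MeCN, the aryl anion being protonated by the medium) to di-tert-butyl 2-(3,5-dimethoxyphenyl)-2-[1-(3,5-dimethoxyphenyl)-2-methoxy-2-(4-methoxyphenyl)ethyl]malonate F2. Ionisation of the benzylic ether (BF3·OEt2, CH2Cl2, −40 °C) and Friedel–Crafts closure at the ring carbon ortho and para to the two methoxy groups then gives 16, the neighbouring stereocentre setting the 4-methoxyphenyl group trans.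

Step 11. Oxidative addition may take place at the wrong bromine or at both, which would give the E bromide or over-reduction. The fallback sets out from 22 and comes back at 34, reversing the order and correcting the geometry with light. Suzuki coupling of 22 with 33 at the more accessible bromine gives the (Z)-bromo(aryl)methylidene indane F3. Hydrogenolysis of the remaining bromine (Bu3SnH, Pd(PPh3)4) gives the E isomer of 34, F4. Triplet-sensitised irradiation (fac-Ir(ppy)3, blue light) should then drive the planar stilbene-like chromophore to its twisted Z form 34, the established direction of photocatalytic E-to-Z isomerisation of styrenes; any E/Z mixture from the first two operations is funnelled the same way.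

Step 3. Poor facial selectivity of the ylide addition, or partial formation of the cis isomer, would leave 7 with insufficient enantiomeric purity. The fallback sets out from 3 (with 4) and comes back at 7, replacing asymmetric induction by resolution. Tetrahydrothiophene and 4 give 1-(4-methoxybenzyl)tetrahydrothiophenium bromide F5. Its ylide (Cs2CO3, MeCN) cyclopropanates 3 to the racemic trans-cyclopropane F6. Preparative chromatography on a chiral stationary phase then delivers 7.

Further compounds

F1 | step 7 | di-tert-butyl 2-[1-(3,5-dimethoxyphenyl)-2-methoxy-2-(4-methoxyphenyl)ethyl]malonate (aryl-bearing carbon as in 7; ether carbon as a mixture) | COc1ccc(C(OC)[C@H](c2cc(OC)cc(OC)c2)C(C(=O)OC(C)(C)C)C(=O)OC(C)(C)C)cc1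
F2 | step 7 | di-tert-butyl 2-(3,5-dimethoxyphenyl)-2-[1-(3,5-dimethoxyphenyl)-2-methoxy-2-(4-methoxyphenyl)ethyl]malonate (ether carbon as a mixture) | COc1ccc(C(OC)[C@H](c2cc(OC)cc(OC)c2)C(c2cc(OC)cc(OC)c2)(C(=O)OC(C)(C)C)C(=O)OC(C)(C)C)cc1
F3 | step 11 | (1Z,2R,3R)-1-{bromo[(2S,3S)-3-(3,5-dimethoxyphenyl)-2-(4-methoxyphenyl)-2,3-dihydro-1-benzofuran-5-yl]methylidene}-2-(3,5-dimethoxyphenyl)-4,6-dimethoxy-3-(4-methoxyphenyl)-2,3-dihydro-1H-indene (bromine syn to the fused ring) | COc1ccc([C@@H]2c3c(OC)cc(OC)cc3/C(=C(\Br)c3ccc4c(c3)[C@H](c3cc(OC)cc(OC)c3)[C@@H](c3ccc(OC)cc3)O4)[C@H]2c2cc(OC)cc(OC)c2)cc1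
F4 | step 11 | (1E,2R,3R) isomer of 34 (aryl group anti to the fused ring) | COc1ccc([C@@H]2c3c(OC)cc(OC)cc3/C(=C/c3ccc4c(c3)[C@H](c3cc(OC)cc(OC)c3)[C@@H](c3ccc(OC)cc3)O4)[C@H]2c2cc(OC)cc(OC)c2)cc1
F5 | step 3 | 1-(4-methoxybenzyl)tetrahydrothiophenium bromide | COc1ccc(C[S+]2CCCC2)cc1.[Br-]
F6 | step 3 | racemic trans (2R*,3R*) form of 7 (one enantiomer drawn) | COc1ccc([C@H]2[C@H](c3cc(OC)cc(OC)c3)C2(C(=O)OC(C)(C)C)C(=O)OC(C)(C)C)cc1
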